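**Retrosynthetic overview**

1. The target is the CH2-bridged dimer of 7-acetyl-3,6,8-trihydroxy-4,4-dimethylnaphthalen-1(4H)-one. The two C2–CH2 bonds are cut last (formaldehyde, Knoevenagel–Michael, as in the presumed biosynthesis).
2. In the monomer, ring B (C1, C2, C3, C4, C4a, C8a) is cut at C2–C3 and at C4–C4a. Isobutyronitrile delivers C3, C4 and both methyl groups to 1,3-diacetyl-5-bromo-2,4-dimethoxybenzene, which already holds ring A, C1, C2 and the C7 acetyl group.
3. Enabling feature: C4a is meta to both oxygens of ring A (on C6 and C8) and ortho to C8a, which carries the C1 carbonyl; its neighbour C5 is the one position that electrophiles attack. Bromine at C5 therefore leads to the aryne C4a≡C5, the C6 oxygen steers the nitrile carbanion to C4a (cine substitution), and the enolate of the acetyl group on C8a closes ring B on the nitrile carbon.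
4. Order of ring formation: ring A is bought (2,6-dimethoxyacetophenone); ring B is made in step 3; step 4 exchanges NH2 for OH at C3 and frees the phenols; step 5 joins the halves.

Key step: step 3

Remark: the target has no stereocentre, so no configuration has to be set. It is drawn as the bis-enol tautomer, and compounds 12 and 15 are drawn the same way. Positions are named by the naphthalene numbering of one half (C1 ketone, C2 bridge carbon, C3 enol carbon, C4 CMe2, C4a, C5 H, C6 OH, C7 acetyl, C8 OH, C8a).

**Route**

Step 1
Reactants: 1 2,6-dimethoxyacetophenone; 2 acetyl chloride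
Product: 3 1,3-diacetyl-2,4-dimethoxybenzene [1,1'-(2,4-dimethoxy-1,3-phenylene)bis(ethan-1-one)]
Conditions: AcCl (1.3 equiv), AlCl3 (2.5 equiv), CH2Cl2, 0 °C; then ice/1 M HCl
Reagents that add atoms: acetyl chloride, CC(=O)Cl
Why: Friedel–Crafts acylation should enter at C3, which is ortho to one methoxy group and para to the other and is the only kind of activated position, while the low temperature should keep the methyl ethers intact.

Step 2
Reactants: 3 1,3-diacetyl-2,4-dimethoxybenzene; 4 N-bromosuccinimide
Product: 5 1,3-diacetyl-5-bromo-2,4-dimethoxybenzene [1,1'-(5-bromo-2,4-dimethoxy-1,3-phenylene)bis(ethan-1-one)]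
Conditions: NBS (1.05 equiv), MeCN, rt, dark
Reagents that add atoms: N-bromosuccinimide, O=C1CCC(=O)N1Br
Why: Electrophilic aromatic bromination should go to C5, ortho to the C4 methoxy group and para to the C2 methoxy group, because the other free position is meta to both ethers, and the polar medium favours ring over side-chain bromination.

Step 3
Reactants: 5 1,3-diacetyl-5-bromo-2,4-dimethoxybenzene; 6 isobutyronitrile
Product: 9 7-acetyl-3-amino-6,8-dimethoxy-4,4-dimethylnaphthalen-1(4H)-one, via aryne bis-enolate 7 (not isolated), via aryl nitrile bis-enolate 8 (not isolated)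
Conditions: 5, LiN(i-Pr)2 (3.5 equiv), THF, −78 °C; then LiCMe2CN (3 equiv, from i-PrCN and LiN(i-Pr)2), −78 °C → 40 °C; then H2O
Reagents that add atoms: isobutyronitrile, CC(C)C#N
Why: Proposed new method: LiN(i-Pr)2 first converts both acetyl groups into lithium enolates, then removes the only ring hydrogen (on C4a, ortho to bromine), and loss of LiBr gives the aryne C4a≡C5, as is known for 2-bromoanisoles under the same base. The lithiated nitrile adds at C4a, meta to the C6 methoxy group whose inductive effect polarises the aryne and stabilises the aryl anion at C5 until diisopropylamine protonates it; the closest known reaction type is the aryne arylation of α-lithiated nitriles with 3-methoxyarynes. The enolate carbon C2 of the acetyl group on C8a then lies beside the nitrile and adds to its carbon C3 in a 6-exo-dig closure of ring B, the Thorpe–Ziegler-type cyclisation known for 5-oxonitriles, and tautomerisation to the anion of the vinylogous amide makes the closure irreversible. No stereocentre is formed. The step needs three selectivities: the site of addition to the aryne is set by the C6 oxygen, and the enolate next to the aryne cannot capture it because that would close a four-membered ring; of the two enolates only the one on C8a is ortho to the nitrile, the C7 enolate being para to it; and attack of enolate oxygen on the nitrile gives an imidate that reverts, whereas attack of carbon ends in the stable enaminone. What is new is the union of these known events in one flask on an arene that carries two ketone enolates.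

Step 4
Reactants: 9 7-acetyl-3-amino-6,8-dimethoxy-4,4-dimethylnaphthalen-1(4H)-one; 10 water
Product: 12 7-acetyl-3,6,8-trihydroxy-4,4-dimethylnaphthalen-1(4H)-one, via dihydroxy enaminone 11 (not isolated)
Conditions: BBr3 (5 equiv), CH2Cl2, −78 °C → rt; then H2O/1,4-dioxane, 80 °C
Reagents that add atoms: water, O
Why: Both methoxy groups are ortho to a chelating carbonyl and should be cleaved by the Lewis acid, and the HBr set free on quenching should hydrolyse the vinylogous amide through its C3 iminium ion, which puts OH in place of NH2.

Step 5
Reactants: 12 7-acetyl-3,6,8-trihydroxy-4,4-dimethylnaphthalen-1(4H)-one (2 equiv); 13 formaldehyde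
Product: 15 2,2'-methylenebis[7-acetyl-3,6,8-trihydroxy-4,4-dimethylnaphthalen-1(4H)-one], via methylene dione 14 (not isolated)
Conditions: 37% aq. CH2O (0.5 equiv), EtOH/H2O, rt
Reagents that add atoms: formaldehyde, C=O
Why: Knoevenagel condensation of the cyclic 1,3-dione at C2 followed by Michael addition of a second dione (the reaction that gives methylenebis(dimedone)) should join the halves, since the doubly acylated ring A is too deactivated to compete.

**Compound list**

1 | 2,6-dimethoxyacetophenone | CC(=O)c1c(OC)cccc1OC | starting material
2 | acetyl chloride | CC(=O)Cl | starting material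
3 | 1,3-diacetyl-2,4-dimethoxybenzene | CC(=O)c1ccc(OC)c(C(C)=O)c1OC | intermediate
4 | N-bromosuccinimide | O=C1CCC(=O)N1Br | starting material
5 | 1,3-diacetyl-5-bromo-2,4-dimethoxybenzene | CC(=O)c1cc(Br)c(OC)c(C(C)=O)c1OC | intermediate
6 | isobutyronitrile (2-methylpropanenitrile) | CC(C)C#N | starting material
7 | aryne bis-enolate: dilithium bis-enolate of 3,5-diacetyl-4,6-dimethoxybenzyne (aryne bond between the later C4a and C5) | [Li+].[Li+].C=C([O-])C1=C(OC)C(C([O-])=C)=C(OC)C#C1 | intermediate
8 | aryl nitrile bis-enolate: dilithium bis-enolate of 2-(2,4-diacetyl-3,5-dimethoxyphenyl)-2-methylpropanenitrile | [Li+].[Li+].C=C([O-])c1c(OC)c(C([O-])=C)c(OC)cc1C(C)(C)C#N | intermediate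
9 | 7-acetyl-3-amino-6,8-dimethoxy-4,4-dimethylnaphthalen-1(4H)-one | CC(=O)c1c(OC)cc2c(c1OC)C(=O)C=C(N)C2(C)C | intermediate
10 | water | O | starting material
11 | dihydroxy enaminone: 7-acetyl-3-amino-6,8-dihydroxy-4,4-dimethylnaphthalen-1(4H)-one | CC(=O)c1c(O)cc2c(c1O)C(=O)C=C(N)C2(C)C | intermediate
12 | 7-acetyl-3,6,8-trihydroxy-4,4-dimethylnaphthalen-1(4H)-one (enol form of the 1,3-dione) | CC(=O)c1c(O)cc2c(c1O)C(=O)C=C(O)C2(C)C | intermediate
13 | formaldehyde | C=O | starting material
14 | methylene dione: 7-acetyl-6,8-dihydroxy-4,4-dimethyl-2-methylidenenaphthalene-1,3(2H,4H)-dione | CC(=O)c1c(O)cc2c(c1O)C(=O)C(=C)C(=O)C2(C)C | intermediate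
15 | 2,2'-methylenebis[7-acetyl-3,6,8-trihydroxy-4,4-dimethylnaphthalen-1(4H)-one] | CC(=O)c1c(O)cc2c(c1O)C(=O)C(CC1=C(O)C(C)(C)c3cc(O)c(C(C)=O)c(O)c3C1=O)=C(O)C2(C)C | target

**Summary**

Total step count: 5. Longest linear sequence: 5 steps (1 → 3 → 5 → 9 → 12 → 15).

Steps most likely to fail:

Step 3 (Proposed new method). The aryne may be captured by diisopropylamide or by an enolate of a second molecule instead of the nitrile carbanion, the base may fail to remove the ring hydrogen from the already dianionic arene, or the sequence may stall before ring closure. The fallback uses known chemistry and makes the two bonds in separate steps; it sets out from isobutyronitrile 6 and comes back at 9. Isobutyronitrile 6 is deprotonated with KN(SiMe3)2 and arylated by nucleophilic aromatic substitution on 1-fluoro-3,5-dimethoxybenzene F1 (bought; toluene, 60 °C) to give 2-(3,5-dimethoxyphenyl)-2-methylpropanenitrile F2. Two Friedel–Crafts acetylations with acetyl chloride 2 and AlCl3 should then give 2-(2,4-diacetyl-3,5-dimethoxyphenyl)-2-methylpropanenitrile F3, because the 2,6-isomer would place both acetyl groups beside the quaternary carbon. KOC(CH3)3 in THF should close ring B by Thorpe–Ziegler addition of the enolate of the ortho acetyl group to the nitrile, which returns to the route at 9.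

Step 1. AlCl3 may cleave the methyl ether next to the new ketone, and the hindered acetyl group may migrate or be lost under the acid. The fallback sets out from 1 and comes back at 3. BBr3 cleaves both ethers of 1 to 2,6-dihydroxyacetophenone F4; acetic acid with BF3·OEt2 at 90 °C acetylates the resorcinol ring ortho to one hydroxyl and para to the other to give 2,4-diacetylresorcinol F5; CH3I and K2CO3 in DMF at 60 °C methylate both chelated hydroxyls and return to the route at 3.

Step 4. Hydrolysis of the vinylogous amide beside the quaternary carbon may be slow, and long heating in acid may remove the C7 acetyl group from the free phenol. The fallback separates the two tasks, sets out from 9 and comes back at 12. Aqueous NaOH in ethanol at reflux hydrolyses the vinylogous amide of 9 first and gives 7-acetyl-3-hydroxy-6,8-dimethoxy-4,4-dimethylnaphthalen-1(4H)-one F6 with loss of ammonia. BCl3 in CH2Cl2 at 0 °C then removes the two methyl groups, each ortho to a chelating carbonyl, without hot aqueous acid, and returns to the route at 12.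

**Further compounds**

F1 | step 3 | 1-fluoro-3,5-dimethoxybenzene (bought) | COc1cc(F)cc(OC)c1
F2 | step 3 | 2-(3,5-dimethoxyphenyl)-2-methylpropanenitrile | COc1cc(OC)cc(C(C)(C)C#N)c1
F3 | step 3 | 2-(2,4-diacetyl-3,5-dimethoxyphenyl)-2-methylpropanenitrile | CC(=O)c1c(OC)c(C(C)=O)c(OC)cc1C(C)(C)C#N
F4 | step 1 | 2,6-dihydroxyacetophenone | CC(=O)c1c(O)cccc1O
F5 | step 1 | 2,4-diacetylresorcinol | CC(=O)c1ccc(O)c(C(C)=O)c1O
F6 | step 4 | 7-acetyl-3-hydroxy-6,8-dimethoxy-4,4-dimethylnaphthalen-1(4H)-one | CC(=O)c1c(OC)cc2c(c1OC)C(=O)C=C(O)C2(C)C
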